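I read this flask at the moment when 20 % of the substrate is converted.

substrate 0.20 M; coupling partner 0.600 equiv; free catalyst 1 mol%

1. apparent order in coupling partner when 20 % of the substrate are converted (percent change of the rate of making product for one percent more coupling partner charged)
2. apparent order in free catalyst when 20 % of the substrate are converted (percent change of the rate of making product for one percent more free catalyst charged)
3. factor on the rate of making product when 20 % of the substrate are converted if coupling partner is charged twice over

- for by-product the idle complex is counted in
- charge of substrate (flask): 0.20 M

    substrate + free catalyst → catalyst intermediate A (k1 = 0.081 M⁻¹ s⁻¹)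
    free catalyst + by-product ⇌ idle complex (K2 = 7.6 M⁻¹, k2 = 0.018 M⁻¹ s⁻¹)
    catalyst intermediate B → by-product + catalyst intermediate C (k3 = 0.0092 s⁻¹)
    coupling partner + catalyst intermediate A → catalyst intermediate B (k4 = 4.6 M⁻¹ s⁻¹)
    catalyst intermediate C → free catalyst + product (k5 = 0.010 s⁻¹)

Free catalyst takes up substrate to give catalyst intermediate A. A takes up coupling partner to give catalyst intermediate B, B sheds by-product to give catalyst intermediate C, and C releases product and free catalyst. Free catalyst also binds by-product reversibly as idle complex.

I count turnovers. Each stop costs a catalyst a wait, and the rate is the catalyst charge divided by the sum of the waits. At the start: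

substrate 61.7 s + partner 1.81 s + the two first-order steps 209 s = 272 s, a rate of 0.0264 M h⁻¹

At the reading, I assume the idle complex is in equilibrium with free catalyst. That stretches the substrate wait by 0.304, the equilibrium constant times the by-product made:

substrate 77.2 s + idle 23.5 s + partner 2.72 s + 209 s = 312 s

This sum, the round time τ, gives 0.0231 M h⁻¹. Thinner substrate alone slows the rate by a factor 1.06, idling alone, reckoned on the full substrate wait, by 1.07, and thinner partner alone by 1.00. Together they give 1.15. Later the partner's wait grows as the partner thins. The partner is the limiting reagent, so I expect product to stop near 0.600 equiv.

I take the partner's order as its share of τ times charge over partner left, and any extra charge adds in full to the partner left at the reading: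

0.0131

Twice the charge cuts its wait to 1.09 s, a factor 1.01. τ contains no catalyst concentration, so I put the catalyst order at one.

The forecast gives 0.013, 1.005 and 1.005, holding that “the rate barely responds to partner”.

The simulation gives 0.013, 1.0 and 1.01, with a rate of 0.0233 M h⁻¹ after 1.57 h. After 25.0 h, coupling partner is down to 0 %, product stands at 60.0 % and substrate at 39 %.

My idle wait of 23.5 s assumes that idle complex returns to free catalyst. The largest single effect on this flask's rate at the reading is that return. In the simulated run without it, the rate is 0.556 of the actual one, so τ read per charged catalyst becomes 561 s. The order in free catalyst in that run is 2.0.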